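A direct plan would build ring A last by refolding a pyrone: Claisen chemistry on ester A1 would give diketo ester A2 and the 4-methoxy-2-pyrone A3, whose lithiated side chain would be acylated with the ring B Weinreb amide A4 to keto pyrone A5; hydroxide would then fold A5 by aldol closure and decarboxylation to the pentabenzyl ether A6. Its weakest steps would be (a) the dianion acylation that makes A2, which would spend two equivalents of an advanced β-keto ester on one crowded bond; (b) the four-step run-up to A4 and its union with lithiated A3, with little gain in complexity, competing benzylic deprotonation and a product more acidic than the substrate; (c) above all the hydroxide-induced fold of A5, which would leave the closure of ring A to chance on the most precious material, since a fully substituted carbon must attack a hindered ketone while retro-Claisen cleavage and other folds compete.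

Plan of the new route. Ring A is a resorcinol monomethyl ether (C1 OMe and C3 OH meta) with carbon on C2, C4, C5 and C6 and the same 4-hydroxybenzyl group on C2, C4 and C6, which is the pattern a vinylketene and a 1-methoxyalkyne deliver. The retrosynthesis cuts ring A at C2–C3, C1–C6 and C3–C4 into cyclobutenone 20 and ynol ether 6. It then cuts 20 at the bond from C5 to its side chain (Grignard reagent 18) and into ketene 11 plus the same ynol ether 6. The diarylmethane of ring B is set earlier through a transient isochroman, so rings arise in the order isochroman (opened again), four-membered carbocycle, ring A. No dianion, no pyrone and no choice between folds remain: the ring B chain is joined as a simple Grignard reagent before ring A exists, and a pericyclic cascade whose regiochemistry is fixed by polarity closes ring A.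

Key step: step 10

Remark: ring A is numbered C1 (OMe), C2, C3 (OH), C4, C5 (chain), C6; the target has no stereocentre; "allyl" means prop-2-en-1-yl, and all phenols except the one on ring A are carried as allyl ethers.

Step 1
Reactants: 1 4-(allyloxy)benzaldehyde
Product: 2 [4-(allyloxy)phenyl]methanol
Conditions: NaBH4, MeOH, 0 °C
Reagents that add atoms: none
Why: Hydride reduction of an aromatic aldehyde by NaBH4, which leaves the allyl ether untouched.

Step 2
Reactants: 2 [4-(allyloxy)phenyl]methanol
Product: 3 1-(allyloxy)-4-(bromomethyl)benzene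
Conditions: PBr3 (0.4 equiv), Et2O, 0 °C; used at once
Reagents that add atoms: phosphorus tribromide, BrP(Br)Br
Why: Conversion of a benzylic alcohol into the bromide through its phosphite ester (SN2 by bromide), run cold because 4-alkoxybenzyl bromides ionise easily.

Step 3
Reactants: 4 2-chloro-1,1-dimethoxyethane, 3 1-(allyloxy)-4-(bromomethyl)benzene
Product: 6 1-(allyloxy)-4-(3-methoxyprop-2-yn-1-yl)benzene, via sodium methoxyethynide 5 (not isolated)
Conditions: 4, NaNH2 (3.0 equiv), liq. NH3, −33 °C; then 3 in THF, −40 to −33 °C; then NH4Cl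
Reagents that add atoms: sodium amide, [Na+].[NH2-] (sodium present only in 5)
Why: Alkylation of an alkoxyacetylide, in which three equivalents of NaNH2 take methanol and HCl out of the chloroacetal and deprotonate the methoxyethyne formed, and the acetylide carbon then displaces the benzylic bromide (SN2) faster than the methoxide by-product does.

Step 4
Reactants: 7 3-(4-hydroxyphenyl)propanoic acid
Product: 9 3-[4-(allyloxy)phenyl]propanoic acid, via allyl ester 8 (not isolated)
Conditions: allyl bromide (2.5 equiv), K2CO3, DMF, 50 °C; then NaOH (2 M aq.), MeOH, 25 °C; then HCl to pH 2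
Reagents that add atoms: allyl bromide, C=CCBr; sodium hydroxide, [Na+].[OH-] (its oxygen ends in the carboxyl group of 9)
Why: Williamson etherification together with carboxylate O-alkylation, followed by saponification of the allyl ester in the same flask, so that only the phenol stays allylated.

Step 5
Reactants: 9 3-[4-(allyloxy)phenyl]propanoic acid, 6 1-(allyloxy)-4-(3-methoxyprop-2-yn-1-yl)benzene
Product: 12 2,4-bis[4-(allyloxy)benzyl]-3-methoxycyclobut-2-en-1-one (racemic), via acid chloride 10 (not isolated), via ketene 11 (not isolated)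
Conditions: 9, (COCl)2, DMF (cat.), CH2Cl2, 25 °C, evaporation; then crude 10 (1.5 equiv) added slowly to 6 and Et3N, CH2Cl2, 40 °C
Reagents that add atoms: oxalyl chloride, O=C(Cl)C(=O)Cl (chlorine present only in 10)
Why: Ketene–ynol ether (2+2) cycloaddition, in which the aldoketene made by dehydrochlorination bonds through its carbonyl carbon to the nucleophilic alkyne carbon remote from oxygen, so that the 3-methoxycyclobutenone forms as one regioisomer (its sp3 centre is racemic and lost later) while slow addition of 10 keeps ketene dimerisation down.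

Step 6
Reactants: 13 2-(3-hydroxyphenyl)ethanol, 1 4-(allyloxy)benzaldehyde
Product: 15 4-[4-(allyloxy)benzyl]-3-(2-hydroxyethyl)phenol, via isochroman 14 (not isolated)
Conditions: TFA, CH2Cl2, 0 to 25 °C; then Et3SiH, 25 °C; then K2CO3, MeOH (cleaves any trifluoroacetate of the primary alcohol)
Reagents that add atoms: none
Why: Oxa-Pictet–Spengler cyclisation followed by ionic hydrogenation, in which the hydroxyethyl chain ties the aldehyde to ring B as an oxocarbenium ion that reaches the carbon ortho to the chain and para to the phenol, and Et3SiH then reduces the doubly benzylic C–O bond of the isochroman, so that the benzyl group arrives at one defined carbon of ring B.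

Step 7
Reactants: 15 4-[4-(allyloxy)benzyl]-3-(2-hydroxyethyl)phenol
Product: 16 2-{5-(allyloxy)-2-[4-(allyloxy)benzyl]phenyl}ethanol
Conditions: allyl bromide, K2CO3, acetone, reflux
Reagents that add atoms: allyl bromide, C=CCBr
Why: Williamson etherification, selective for the phenoxide because K2CO3 does not deprotonate the primary alcohol.

Step 8
Reactants: 16 2-{5-(allyloxy)-2-[4-(allyloxy)benzyl]phenyl}ethanol
Product: 17 4-(allyloxy)-1-[4-(allyloxy)benzyl]-2-(2-bromoethyl)benzene
Conditions: CBr4, PPh3, CH2Cl2, 0 °C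
Reagents that add atoms: carbon tetrabromide, BrC(Br)(Br)Br
Why: Appel reaction, an SN2 displacement on the alkoxyphosphonium ion under neutral conditions that the allyl ethers tolerate.

Step 9
Reactants: 17 4-(allyloxy)-1-[4-(allyloxy)benzyl]-2-(2-bromoethyl)benzene, 12 2,4-bis[4-(allyloxy)benzyl]-3-methoxycyclobut-2-en-1-one
Product: 20 2,4-bis[4-(allyloxy)benzyl]-3-(2-{5-(allyloxy)-2-[4-(allyloxy)benzyl]phenyl}ethyl)cyclobut-2-en-1-one (racemic), via Grignard reagent 18 (not isolated), via cyclobutenol 19 (not isolated)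
Conditions: 17, Mg, THF, 40 °C; then 12, THF, −78 to −40 °C; then 1 M HCl, −40 to 25 °C
Reagents that add atoms: magnesium, [Mg] (present only in 18); water, O (carbonyl oxygen of 20)
Why: Grignard addition to a vinylogous ester followed by acid-induced carbonyl transposition (Stork–Danheiser type), in which ionisation of the tertiary carbinol gives a methoxy-stabilised cyclobutenyl cation that water turns into the enone; since 12 is the enol ether of a symmetrical 1,3-dione, 1,2-addition and addition–elimination lead to the same product, and the cold acid quench forestalls oxyanion-accelerated opening of the cyclobutenolate.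

Step 10
Reactants: 20 2,4-bis[4-(allyloxy)benzyl]-3-(2-{5-(allyloxy)-2-[4-(allyloxy)benzyl]phenyl}ethyl)cyclobut-2-en-1-one, 6 1-(allyloxy)-4-(3-methoxyprop-2-yn-1-yl)benzene
Product: 25 2,4,6-tris[4-(allyloxy)benzyl]-3-(2-{5-(allyloxy)-2-[4-(allyloxy)benzyl]phenyl}ethyl)-5-methoxyphenol, via vinylketene 21 (not isolated), via alkenylcyclobutenone 22 (not isolated), via dienylketene 23 (not isolated), via cyclohexadienone 24 (not isolated)
Conditions: 6 (2 equiv), toluene, 80 °C then 110 °C, sealed tube, under argon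
Reagents that add atoms: none
Why: Heating opens cyclobutenone 20 by 4π electrocyclic ring opening (the benzyl group on the sp3 carbon turning outward) to vinylketene 21, which adds ynol ether 6 in a (2+2) cycloaddition with the ketene carbonyl carbon bonding to the alkyne carbon remote from OMe; the alkenylcyclobutenone 22 opens in a second 4π step to dienylketene 23, 6π electrocyclic closure gives cyclohexadienone 24, and enolisation gives phenol 25. The closest known reaction type is the Danheiser benzannulation of cyclobutenones with 1-alkoxyalkynes to resorcinol monoethers. Ring A closes by disrotatory 6π electrocyclisation of 23 (bond C3–C4), after the (2+2) step has made C2–C3 and C1–C6, and the four-membered ring of 22 is only a relay that is opened again. No stereocentre has to be controlled, since the sp3 centres of 20, 22 and 24 all end as sp2 carbons of the arene. The step needs a single orientation of 6 and capture of 21 before it dimerises: the polarity of ketene and ynol ether places OMe meta to OH with a benzyl group between them, an excess of 6 favours the cross reaction, a methyl ynol ether cannot lose an alkene by retro-ene reaction, and the aryl allyl ethers stay far below the temperature of the aromatic Claisen rearrangement. Because the substituents on both sides of C5 are the same benzyl group, the two benzyl-bearing carbons of 20 need no differentiation.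

Step 11
Reactants: 25 2,4,6-tris[4-(allyloxy)benzyl]-3-(2-{5-(allyloxy)-2-[4-(allyloxy)benzyl]phenyl}ethyl)-5-methoxyphenol
Product: 26 bleochrin B
Conditions: Pd(PPh3)4 (10 mol %), morpholine (15 equiv), THF, 40 °C, under argon
Reagents that add atoms: none
Why: Tsuji–Trost type deallylation, in which zerovalent palladium ionises each aryl allyl ether to a π-allylpalladium complex and a phenoxide, morpholine takes up the allyl group, and the methyl ether and all C–C bonds are inert.

Compound list
1 | 4-(allyloxy)benzaldehyde | C=CCOc1ccc(C=O)cc1 | starting material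
2 | [4-(allyloxy)phenyl]methanol | C=CCOc1ccc(CO)cc1 | intermediate
3 | 1-(allyloxy)-4-(bromomethyl)benzene | C=CCOc1ccc(CBr)cc1 | intermediate
4 | 2-chloro-1,1-dimethoxyethane | COC(CCl)OC | starting material
5 | sodium methoxyethynide (not isolated) | [Na+].[C-]#COC | intermediate
6 | 1-(allyloxy)-4-(3-methoxyprop-2-yn-1-yl)benzene | COC#CCc1ccc(OCC=C)cc1 | intermediate
7 | 3-(4-hydroxyphenyl)propanoic acid | OC(=O)CCc1ccc(O)cc1 | starting material
8 | allyl 3-[4-(allyloxy)phenyl]propanoate (not isolated) | C=CCOC(=O)CCc1ccc(OCC=C)cc1 | intermediate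
9 | 3-[4-(allyloxy)phenyl]propanoic acid | OC(=O)CCc1ccc(OCC=C)cc1 | intermediate
10 | 3-[4-(allyloxy)phenyl]propanoyl chloride (not isolated) | ClC(=O)CCc1ccc(OCC=C)cc1 | intermediate
11 | 3-[4-(allyloxy)phenyl]prop-1-en-1-one (ketene, not isolated) | O=C=CCc1ccc(OCC=C)cc1 | intermediate
12 | 2,4-bis[4-(allyloxy)benzyl]-3-methoxycyclobut-2-en-1-one (racemic) | COC1=C(Cc2ccc(OCC=C)cc2)C(=O)C1Cc1ccc(OCC=C)cc1 | intermediate
13 | 2-(3-hydroxyphenyl)ethanol | OCCc1cccc(O)c1 | starting material
14 | 1-[4-(allyloxy)phenyl]-3,4-dihydro-1H-2-benzopyran-6-ol (racemic, not isolated) | Oc1ccc2c(c1)CCOC2c1ccc(OCC=C)cc1 | intermediate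
15 | 4-[4-(allyloxy)benzyl]-3-(2-hydroxyethyl)phenol | OCCc1cc(O)ccc1Cc1ccc(OCC=C)cc1 | intermediate
16 | 2-{5-(allyloxy)-2-[4-(allyloxy)benzyl]phenyl}ethanol | OCCc1cc(OCC=C)ccc1Cc1ccc(OCC=C)cc1 | intermediate
17 | 4-(allyloxy)-1-[4-(allyloxy)benzyl]-2-(2-bromoethyl)benzene | BrCCc1cc(OCC=C)ccc1Cc1ccc(OCC=C)cc1 | intermediate
18 | (2-{5-(allyloxy)-2-[4-(allyloxy)benzyl]phenyl}ethyl)magnesium bromide (not isolated) | Br[Mg]CCc1cc(OCC=C)ccc1Cc1ccc(OCC=C)cc1 | intermediate
19 | 2,4-bis[4-(allyloxy)benzyl]-1-(2-{5-(allyloxy)-2-[4-(allyloxy)benzyl]phenyl}ethyl)-3-methoxycyclobut-2-en-1-ol (diastereomer mixture, not isolated) | COC1=C(Cc2ccc(OCC=C)cc2)C(O)(CCc2cc(OCC=C)ccc2Cc2ccc(OCC=C)cc2)C1Cc1ccc(OCC=C)cc1 | intermediate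
20 | 2,4-bis[4-(allyloxy)benzyl]-3-(2-{5-(allyloxy)-2-[4-(allyloxy)benzyl]phenyl}ethyl)cyclobut-2-en-1-one (racemic) | O=C1C(Cc2ccc(OCC=C)cc2)=C(CCc2cc(OCC=C)ccc2Cc2ccc(OCC=C)cc2)C1Cc1ccc(OCC=C)cc1 | intermediate
21 | (3E)-2-[4-(allyloxy)benzyl]-3-(2-{5-(allyloxy)-2-[4-(allyloxy)benzyl]phenyl}ethyl)-5-[4-(allyloxy)phenyl]penta-1,3-dien-1-one (vinylketene, not isolated) | O=C=C(Cc1ccc(OCC=C)cc1)/C(CCc1cc(OCC=C)ccc1Cc1ccc(OCC=C)cc1)=C/Cc1ccc(OCC=C)cc1 | intermediate
22 | 2,4-bis[4-(allyloxy)benzyl]-4-[(2E)-1-[4-(allyloxy)phenyl]-5-{5-(allyloxy)-2-[4-(allyloxy)benzyl]phenyl}pent-2-en-3-yl]-3-methoxycyclobut-2-en-1-one (racemic, not isolated) | COC1=C(Cc2ccc(OCC=C)cc2)C(=O)C1(Cc1ccc(OCC=C)cc1)/C(CCc1cc(OCC=C)ccc1Cc1ccc(OCC=C)cc1)=C/Cc1ccc(OCC=C)cc1 | intermediate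
23 | (3E,5E)-2,4-bis[4-(allyloxy)benzyl]-5-(2-{5-(allyloxy)-2-[4-(allyloxy)benzyl]phenyl}ethyl)-7-[4-(allyloxy)phenyl]-3-methoxyhepta-1,3,5-trien-1-one (dienylketene, not isolated) | O=C=C(Cc1ccc(OCC=C)cc1)/C(OC)=C(Cc1ccc(OCC=C)cc1)\C(CCc1cc(OCC=C)ccc1Cc1ccc(OCC=C)cc1)=C\Cc1ccc(OCC=C)cc1 | intermediate
24 | 2,4,6-tris[4-(allyloxy)benzyl]-5-(2-{5-(allyloxy)-2-[4-(allyloxy)benzyl]phenyl}ethyl)-3-methoxycyclohexa-2,4-dien-1-one (racemic, not isolated) | O=C1C(Cc2ccc(OCC=C)cc2)=C(OC)C(Cc2ccc(OCC=C)cc2)=C(CCc2cc(OCC=C)ccc2Cc2ccc(OCC=C)cc2)C1Cc1ccc(OCC=C)cc1 | intermediate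
25 | 2,4,6-tris[4-(allyloxy)benzyl]-3-(2-{5-(allyloxy)-2-[4-(allyloxy)benzyl]phenyl}ethyl)-5-methoxyphenol | COc1c(Cc2ccc(OCC=C)cc2)c(O)c(Cc2ccc(OCC=C)cc2)c(CCc2cc(OCC=C)ccc2Cc2ccc(OCC=C)cc2)c1Cc1ccc(OCC=C)cc1 | intermediate
26 | bleochrin B (no stereocentre) | COc1c(Cc2ccc(O)cc2)c(O)c(Cc2ccc(O)cc2)c(CCc2cc(O)ccc2Cc2ccc(O)cc2)c1Cc1ccc(O)cc1 | target

Total step count: 11. Longest linear sequence: 7 steps (steps 1, 2, 3, 5, 9, 10, 11).

Steps most likely to fail

Step 10. The doubly substituted vinylketene 21 may be captured too slowly by the internal ynol ether, so that ketene dimerisation, acylation of the product phenol or decomposition of 6 takes over. The fallback takes ring A as a preformed arene instead of building it. It sets out from bromide 17: zinc insertion (Zn, LiCl, THF) would give (2-{5-(allyloxy)-2-[4-(allyloxy)benzyl]phenyl}ethyl)zinc bromide F1. Negishi coupling (Pd(OAc)2, SPhos, THF) with the sodium salt of commercial 3-bromo-5-methoxyphenol would give the bibenzyl 3-(2-{5-(allyloxy)-2-[4-(allyloxy)benzyl]phenyl}ethyl)-5-methoxyphenol F2. Threefold Friedel–Crafts benzylation of F2 with alcohol 2 (Sc(OTf)3, MeNO2, 25 °C) at C2, C4 and C6, the only free positions of the resorcinol ring, would come back to the route at 25.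

Step 3. The benzylic bromide may be lost to methoxide or ammonia, and residual amide may isomerise the propargylic ynol ether to an allenyl ether. The fallback makes the acetylide without amide or alkoxide in the flask and sets out from bromide 3. Trichloroethylene and KOMe would give (E)-1,2-dichloro-1-methoxyethene F3, and n-BuLi (2 equiv, THF, −78 °C) would turn it by elimination and chlorine–lithium exchange into lithium methoxyethynide F4. Alkylation of F4 with 3 (DMPU, −78 to 0 °C) would come back to the route at 6.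

Step 5. Dimerisation of aldoketene 11 may outrun its cycloaddition with the ynol ether. The fallback replaces the ketene by a keteniminium ion, which cannot dimerise, and sets out from acid chloride 10. Me2NH would give N,N-dimethyl-3-[4-(allyloxy)phenyl]propanamide F5, and Tf2O with 2,4,6-collidine (CH2Cl2, −20 °C) would give the keteniminium triflate F6. Cycloaddition of F6 with 6 would give the cyclobuteniminium triflate F7, and hydrolysis of F7 (aq. NaHCO3) would come back to the route at 12.

Further compounds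
F1 | step 10 | (2-{5-(allyloxy)-2-[4-(allyloxy)benzyl]phenyl}ethyl)zinc bromide | Br[Zn]CCc1cc(OCC=C)ccc1Cc1ccc(OCC=C)cc1
F2 | step 10 | 3-(2-{5-(allyloxy)-2-[4-(allyloxy)benzyl]phenyl}ethyl)-5-methoxyphenol | COc1cc(O)cc(CCc2cc(OCC=C)ccc2Cc2ccc(OCC=C)cc2)c1
F3 | step 3 | (E)-1,2-dichloro-1-methoxyethene | CO/C(Cl)=C\Cl
F4 | step 3 | lithium methoxyethynide | [Li+].[C-]#COC
F5 | step 5 | N,N-dimethyl-3-[4-(allyloxy)phenyl]propanamide | CN(C)C(=O)CCc1ccc(OCC=C)cc1
F6 | step 5 | N-{3-[4-(allyloxy)phenyl]prop-1-en-1-ylidene}-N-methylmethanaminium trifluoromethanesulfonate | C[N+](C)=C=CCc1ccc(OCC=C)cc1.[O-]S(=O)(=O)C(F)(F)F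
F7 | step 5 | N-{2,4-bis[4-(allyloxy)benzyl]-3-methoxycyclobut-2-en-1-ylidene}-N-methylmethanaminium trifluoromethanesulfonate (racemic) | C[N+](C)=C1C(Cc2ccc(OCC=C)cc2)=C(OC)C1Cc1ccc(OCC=C)cc1.[O-]S(=O)(=O)C(F)(F)F
A1 | direct plan | methyl 3-[4-(benzyloxy)phenyl]propanoate | COC(=O)CCc1ccc(OCc2ccccc2)cc1
A2 | direct plan | methyl 2,4-bis[4-(benzyloxy)benzyl]-7-[4-(benzyloxy)phenyl]-3,5-dioxoheptanoate | COC(=O)C(Cc1ccc(OCc2ccccc2)cc1)C(=O)C(Cc1ccc(OCc2ccccc2)cc1)C(=O)CCc1ccc(OCc2ccccc2)cc1
A3 | direct plan | 3,5-bis[4-(benzyloxy)benzyl]-6-{2-[4-(benzyloxy)phenyl]ethyl}-4-methoxy-2H-pyran-2-one | COC1=C(Cc2ccc(OCc3ccccc3)cc2)C(=O)OC(CCc2ccc(OCc3ccccc3)cc2)=C1Cc1ccc(OCc2ccccc2)cc1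
A4 | direct plan | 3-{5-(benzyloxy)-2-[4-(benzyloxy)benzyl]phenyl}-N-methoxy-N-methylpropanamide | CON(C)C(=O)CCc1cc(OCc2ccccc2)ccc1Cc1ccc(OCc2ccccc2)cc1
A5 | direct plan | 3,5-bis[4-(benzyloxy)benzyl]-6-(1-[4-(benzyloxy)phenyl]-5-{5-(benzyloxy)-2-[4-(benzyloxy)benzyl]phenyl}-3-oxopentan-2-yl)-4-methoxy-2H-pyran-2-one (racemic) | COC1=C(Cc2ccc(OCc3ccccc3)cc2)C(=O)OC(C(Cc2ccc(OCc3ccccc3)cc2)C(=O)CCc2cc(OCc3ccccc3)ccc2Cc2ccc(OCc3ccccc3)cc2)=C1Cc1ccc(OCc2ccccc2)cc1
A6 | direct plan | 2,4,6-tris[4-(benzyloxy)benzyl]-3-(2-{5-(benzyloxy)-2-[4-(benzyloxy)benzyl]phenyl}ethyl)-5-methoxyphenol | COc1c(Cc2ccc(OCc3ccccc3)cc2)c(O)c(Cc2ccc(OCc3ccccc3)cc2)c(CCc2cc(OCc3ccccc3)ccc2Cc2ccc(OCc3ccccc3)cc2)c1Cc1ccc(OCc2ccccc2)cc1
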